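**Retrosynthetic overview**

1. The target 19 comes from the bis-silyl ether 18 by a buffered desilylation that leaves C3 untouched.
2. Key disconnection: the C2–C3 bond of the chroman-4-one (ring C). C2 and the 5-OCH3 carbon are the two methoxy carbons of one symmetric 2,6-dimethoxyaryl α-aryl-α-diazoketone 16. An enantioselective Rh-carbenoid insertion into one O–CH3 C–H bond closes ring C (O1–C2–C3–C4–C4a–C8a) and sets C3; the twin methoxy group stays as 5-OMe.
3. Diazoketone 16 comes from acyldiazomethane 6 and iodochromene 15 by Pd-catalysed C–H arylation of the diazo carbon (C3–C1' bond).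
4. Fragment 6 derives from 4-hydroxy-2,6-dimethoxybenzaldehyde (ring A). Fragment 15 derives from 5-iodosalicylaldehyde by propargyl ether Claisen/oxa-6π cyclisation and Dakin oxidation.
5. Ring order: the 2,2-dimethylpyran of the B-ring chromene first (step 5), ring C last (step 9).

Key step: step 9

Assumption: the sense of induction of the dirhodium catalyst in step 9 has to be assigned on the first run. The route is written for the Rh2(PTAD)4 enantiomer that furnishes the (3S) product.

Remark on numbering: compounds that deliver carbon to the skeleton carry numbers. Protecting-group and redox reagents are given by name and SMILES on the reagent line.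

**Route**

Step 1
Reactants: 1 4-hydroxy-2,6-dimethoxybenzaldehyde
Product: 2 2,6-dimethoxy-4-[(triisopropylsilyl)oxy]benzaldehyde
Conditions: TIPSCl (1.2 equiv), imidazole (2.5 equiv), DMF, 0 °C to rt
Reagents that add atoms: triisopropylsilyl chloride, CC(C)[Si](Cl)(C(C)C)C(C)C
Why: Standard O-silylation of the only free phenol; the bulky TIPS ether should survive the acidic, basic and carbenoid steps that follow.

Step 2
Reactants: 2 2,6-dimethoxy-4-[(triisopropylsilyl)oxy]benzaldehyde
Product: 3 2,6-dimethoxy-4-[(triisopropylsilyl)oxy]benzoic acid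
Conditions: NaClO2, NaH2PO4, 2-methyl-2-butene, t-BuOH/THF/H2O, 0 °C to rt
Reagents that add atoms: sodium chlorite, [Na+].[O-]Cl=O
Why: Pinnick oxidation tolerates the hindered, electron-rich aldehyde, and the alkene scavenger keeps hypochlorous acid away from the arene.

Step 3
Reactants: 3 2,6-dimethoxy-4-[(triisopropylsilyl)oxy]benzoic acid; 4 trimethylsilyldiazomethane
Product: 6 2-diazo-1-{2,6-dimethoxy-4-[(triisopropylsilyl)oxy]phenyl}ethan-1-one, via acid chloride 5 (not isolated)
Conditions: (COCl)2, DMF (cat.), CH2Cl2, 0 °C to rt, evaporate; then 4 (2 equiv), THF/MeCN, 0 °C to rt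
Reagents that add atoms: oxalyl chloride, ClC(=O)C(=O)Cl (supplies the chlorine of 5 only)
Why: Arndt–Eistert-type acylation of the diazo carbon by the electron-rich aroyl chloride; chloride removes the silyl group, so the acyldiazomethane should form without free HCl.

Step 4
Reactants: 7 2-hydroxy-5-iodobenzaldehyde; 8 3-chloro-3-methylbut-1-yne
Product: 9 5-iodo-2-[(2-methylbut-3-yn-2-yl)oxy]benzaldehyde
Conditions: DBU, CuCl2·2H2O (cat.), MeCN, 0 °C to rt
Reagents that add atoms: none
Why: Copper-catalysed propargylic substitution is the established O-alkylation of electron-poor, chelated phenols with tertiary propargylic chlorides.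

Step 5
Reactants: 9 5-iodo-2-[(2-methylbut-3-yn-2-yl)oxy]benzaldehyde
Product: 12 6-iodo-2,2-dimethyl-2H-chromene-8-carbaldehyde, via allenylphenol 10 (not isolated), via o-quinone methide 11 (not isolated)
Conditions: N,N-diethylaniline, 190 °C
Reagents that add atoms: none
Why: Aryl propargyl ether Claisen rearrangement to the only free ortho position, then tautomerisation, [1,5]-H shift and oxa-6π electrocyclisation should give the 2,2-dimethyl-2H-pyran ring.

Step 6
Reactants: 12 6-iodo-2,2-dimethyl-2H-chromene-8-carbaldehyde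
Product: 14 6-iodo-2,2-dimethyl-2H-chromen-8-ol, via aryl formate 13 (not isolated)
Conditions: 30% H2O2, H2SO4 (cat.), MeOH, rt
Reagents that add atoms: hydrogen peroxide, OO
Why: Acid-catalysed Dakin oxidation, in which the ortho-alkoxy group promotes aryl migration and the formate is methanolysed in the flask; the peracid-free medium should spare the chromene double bond.

Step 7
Reactants: 14 6-iodo-2,2-dimethyl-2H-chromen-8-ol
Product: 15 [(6-iodo-2,2-dimethyl-2H-chromen-8-yl)oxy]triisopropylsilane
Conditions: TIPSCl, imidazole, DMAP (cat.), DMF, rt to 40 °C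
Reagents that add atoms: triisopropylsilyl chloride, CC(C)[Si](Cl)(C(C)C)C(C)C
Why: Standard O-silylation masks the phenol, which would otherwise undergo O–H insertion with the carbenoid of step 9.

Step 8
Reactants: 6 2-diazo-1-{2,6-dimethoxy-4-[(triisopropylsilyl)oxy]phenyl}ethan-1-one; 15 [(6-iodo-2,2-dimethyl-2H-chromen-8-yl)oxy]triisopropylsilane
Product: 16 2-diazo-1-{2,6-dimethoxy-4-[(triisopropylsilyl)oxy]phenyl}-2-{2,2-dimethyl-8-[(triisopropylsilyl)oxy]-2H-chromen-6-yl}ethan-1-one
Conditions: Pd(PPh3)4 (5 mol%), Ag2CO3 (0.5 equiv), Et3N (2 equiv), toluene, rt, dark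
Reagents that add atoms: none
Why: Pd-catalysed C–H arylation of an acyldiazomethane with an aryl iodide (oxidative addition, silver-assisted metalation of the diazo C–H, reductive elimination) keeps the diazo group at room temperature.

Step 9
Reactants: 16 2-diazo-1-{2,6-dimethoxy-4-[(triisopropylsilyl)oxy]phenyl}-2-{2,2-dimethyl-8-[(triisopropylsilyl)oxy]-2H-chromen-6-yl}ethan-1-one
Product: 18 (3S)-3-{2,2-dimethyl-8-[(triisopropylsilyl)oxy]-2H-chromen-6-yl}-5-methoxy-7-[(triisopropylsilyl)oxy]chroman-4-one, via rhodium carbenoid 17 (not isolated)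
Conditions: Rh2(PTAD)4 (1 mol%, using the enantiomer that gives the (3S)-chromanone), 4 Å MS, CH2Cl2, 40 °C, addition of 16 by syringe pump over 3 h (final 0.01 M)
Reagents that add atoms: none
Why: Proposed new method: the catalyst should expel N2 from 16 to give the donor/acceptor rhodium carbenoid 17, whose electrophilic carbon inserts through a concerted, asynchronous, hydride-transfer-like three-centre transition state into a C–H bond of the neighbouring O–CH3 group, which is activated by the oxygen lone pair, and so forms the C2–C3 bond. The closest known reactions are the Rh(II)-catalysed C–H insertion of o-alkoxyaryl diazoketones at O–CH2R to give chroman-4-ones and the enantioselective intermolecular insertion of aryl(acceptor) carbenoids into methyl ether C–H bonds; the new element is their combination on a primary O–CH3 with an α-aryl-α-diazoketone. Ring C (O1–C2–C3–C4–C4a–C8a) closes by 1,6-C–H insertion, that is a six-membered ring by C–C bond formation, since the 1,5-position is the ether oxygen and carries no hydrogen. C3 is the carbenoid carbon, and its configuration is set by the chiral carboxylate pocket, which decides which carbenoid face meets the C–H bond (catalyst control, no other stereocentre present). The step needs insertion to win over reversible five-membered oxonium ylide formation at the same methoxy oxygen with [1,2]-methyl shift and over intermolecular cyclopropanation of the chromene C3=C4 bond; the poor migratory aptitude of methyl, slow addition at high dilution and the hindered cis-alkene next to the gem-dimethyl carbon should secure this. The two ortho methoxy groups are homotopic, so every rotamer offers an O–CH3 and no regiochemical issue arises, and the neutral medium should leave the enolisable C3–H stereocentre intact.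

Step 10
Reactants: 18 (3S)-3-{2,2-dimethyl-8-[(triisopropylsilyl)oxy]-2H-chromen-6-yl}-5-methoxy-7-[(triisopropylsilyl)oxy]chroman-4-one
Product: 19 (3S)-7-hydroxy-3-(8-hydroxy-2,2-dimethyl-2H-chromen-6-yl)-5-methoxychroman-4-one
Conditions: TBAF (2.4 equiv), AcOH (3 equiv), THF, 0 °C
Reagents that add atoms: none
Why: Fluoride-induced cleavage of both aryl silyl ethers; the acetic acid buffer should keep the medium non-basic so that the α-aryl ketone stereocentre at C3 is not enolised.

**Compound list**

1 | 4-hydroxy-2,6-dimethoxybenzaldehyde | COc1cc(O)cc(OC)c1C=O | starting material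
2 | 2,6-dimethoxy-4-[(triisopropylsilyl)oxy]benzaldehyde | COc1cc(O[Si](C(C)C)(C(C)C)C(C)C)cc(OC)c1C=O | intermediate
3 | 2,6-dimethoxy-4-[(triisopropylsilyl)oxy]benzoic acid | COc1cc(O[Si](C(C)C)(C(C)C)C(C)C)cc(OC)c1C(=O)O | intermediate
4 | trimethylsilyldiazomethane | C[Si](C)(C)C=[N+]=[N-] | starting material
5 | 2,6-dimethoxy-4-[(triisopropylsilyl)oxy]benzoyl chloride (not isolated) | COc1cc(O[Si](C(C)C)(C(C)C)C(C)C)cc(OC)c1C(=O)Cl | intermediate
6 | 2-diazo-1-{2,6-dimethoxy-4-[(triisopropylsilyl)oxy]phenyl}ethan-1-one | COc1cc(O[Si](C(C)C)(C(C)C)C(C)C)cc(OC)c1C(=O)C=[N+]=[N-] | intermediate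
7 | 2-hydroxy-5-iodobenzaldehyde | O=Cc1cc(I)ccc1O | starting material
8 | 3-chloro-3-methylbut-1-yne | C#CC(C)(C)Cl | starting material
9 | 5-iodo-2-[(2-methylbut-3-yn-2-yl)oxy]benzaldehyde | O=Cc1cc(I)ccc1OC(C)(C)C#C | intermediate
10 | 2-hydroxy-5-iodo-3-(3-methylbuta-1,2-dien-1-yl)benzaldehyde, allenylphenol (not isolated) | O=Cc1cc(I)cc(C=C=C(C)C)c1O | intermediate
11 | 3-iodo-5-(3-methylbut-2-en-1-ylidene)-6-oxocyclohexa-1,3-diene-1-carbaldehyde, o-quinone methide (not isolated) | O=CC1=CC(I)=CC(=CC=C(C)C)C1=O | intermediate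
12 | 6-iodo-2,2-dimethyl-2H-chromene-8-carbaldehyde | O=Cc1cc(I)cc2c1OC(C)(C)C=C2 | intermediate
13 | 6-iodo-2,2-dimethyl-2H-chromen-8-yl formate (not isolated) | O=COc1cc(I)cc2c1OC(C)(C)C=C2 | intermediate
14 | 6-iodo-2,2-dimethyl-2H-chromen-8-ol | Oc1cc(I)cc2c1OC(C)(C)C=C2 | intermediate
15 | [(6-iodo-2,2-dimethyl-2H-chromen-8-yl)oxy]triisopropylsilane | CC(C)[Si](Oc1cc(I)cc2c1OC(C)(C)C=C2)(C(C)C)C(C)C | intermediate
16 | 2-diazo-1-{2,6-dimethoxy-4-[(triisopropylsilyl)oxy]phenyl}-2-{2,2-dimethyl-8-[(triisopropylsilyl)oxy]-2H-chromen-6-yl}ethan-1-one | COc1cc(O[Si](C(C)C)(C(C)C)C(C)C)cc(OC)c1C(=O)C(=[N+]=[N-])c1cc(O[Si](C(C)C)(C(C)C)C(C)C)c2c(c1)C=CC(C)(C)O2 | intermediate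
17 | rhodium carbenoid of 16, dirhodium tetracarboxylate ligand sphere omitted (not isolated) | COc1cc(O[Si](C(C)C)(C(C)C)C(C)C)cc(OC)c1C(=O)C(=[Rh])c1cc(O[Si](C(C)C)(C(C)C)C(C)C)c2c(c1)C=CC(C)(C)O2 | intermediate
18 | (3S)-3-{2,2-dimethyl-8-[(triisopropylsilyl)oxy]-2H-chromen-6-yl}-5-methoxy-7-[(triisopropylsilyl)oxy]chroman-4-one | COc1cc(O[Si](C(C)C)(C(C)C)C(C)C)cc2c1C(=O)[C@@H](c1cc(O[Si](C(C)C)(C(C)C)C(C)C)c3c(c1)C=CC(C)(C)O3)CO2 | intermediate
19 | (3S)-7-hydroxy-3-(8-hydroxy-2,2-dimethyl-2H-chromen-6-yl)-5-methoxychroman-4-one | COc1cc(O)cc2c1C(=O)[C@@H](c1cc(O)c3c(c1)C=CC(C)(C)O3)CO2 | target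

**Step count**

Total: 10 steps. Longest linear sequence: 7 steps (steps 4, 5, 6, 7, 8, 9, 10, from 7 to 19).

**Steps most likely to fail**

1. Step 9 (proposed new method). The carbenoid may be diverted into oxonium ylide formation at the ortho methoxy oxygen with [1,2]-methyl shift, or into intermolecular cyclopropanation of the chromene double bond. The insertion may also run with poor facial selectivity at the carbenoid carbon.

Fallback (known chemistry): it sets out from 15 and returns to the route at 18.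
- Miyaura borylation of 15 (B2pin2, PdCl2(dppf), KOAc, dioxane, 80 °C) should give 2-{2,2-dimethyl-8-[(triisopropylsilyl)oxy]-2H-chromen-6-yl}-4,4,5,5-tetramethyl-1,3,2-dioxaborolane F1.
- In parallel, commercial 1-(2,4-dihydroxy-6-methoxyphenyl)ethan-1-one (COc1cc(O)cc(O)c1C(C)=O) would be silylated at the non-chelated 4-OH (TIPSCl, imidazole, DMF) to 1-{2-hydroxy-6-methoxy-4-[(triisopropylsilyl)oxy]phenyl}ethan-1-one F2.
- Condensation of F2 with DMF dimethyl acetal (90 °C) should give (E)-3-(dimethylamino)-1-{2-hydroxy-6-methoxy-4-[(triisopropylsilyl)oxy]phenyl}prop-2-en-1-one F3.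
- Iodocyclisation of F3 (I2, pyridine, CHCl3, rt) should give 3-iodo-5-methoxy-7-[(triisopropylsilyl)oxy]-4H-chromen-4-one F4.
- Suzuki coupling of F1 with F4 (Pd(PPh3)4, K3PO4, dioxane/H2O, 80 °C) should give the isoflavone 3-{2,2-dimethyl-8-[(triisopropylsilyl)oxy]-2H-chromen-6-yl}-5-methoxy-7-[(triisopropylsilyl)oxy]-4H-chromen-4-one F5.
- Asymmetric transfer hydrogenation of F5 with dynamic kinetic resolution (Ru(II)–TsDPEN catalyst of the antipode that delivers the 3S,4S product, HCO2H/Et3N, EtOAc, 40 °C) should reduce the enone and the ketone to (3S,4S)-cis-3-{2,2-dimethyl-8-[(triisopropylsilyl)oxy]-2H-chromen-6-yl}-5-methoxy-7-[(triisopropylsilyl)oxy]chroman-4-ol F6.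
- Buffered Dess–Martin oxidation of F6 (NaHCO3, CH2Cl2, 0 °C) should then give 18 without touching C3.

2. Step 8. The diazo group may be lost through palladium carbene formation and migratory insertion, or oxidative addition of the electron-rich iodide may be too slow at a temperature the diazo compound tolerates.

Fallback: it sets out from 3 and 15 and returns at 16.
- Acid 3 with MeLi (2.2 equiv, THF, 0 °C) should give the methyl ketone 1-{2,6-dimethoxy-4-[(triisopropylsilyl)oxy]phenyl}ethan-1-one F7.
- Pd-catalysed enolate α-arylation of F7 with 15 (Pd2(dba)3, Xantphos, K3PO4, toluene, 90 °C) should give the deoxybenzoin 1-{2,6-dimethoxy-4-[(triisopropylsilyl)oxy]phenyl}-2-{2,2-dimethyl-8-[(triisopropylsilyl)oxy]-2H-chromen-6-yl}ethan-1-one F8.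
- Regitz diazo transfer to F8 (p-ABSA, DBU, MeCN, 0 °C to rt) should give 16.

3. Step 6. Acid-promoted addition of methanol or oxidative attack at the electron-rich chromene double bond may compete with aryl migration, or hydride migration may lead to over-oxidation at the aldehyde carbon.

Fallback: it carries the oxygen from the start and unveils it by demethylation instead of creating it by oxidation. It sets out from 8, together with commercial 4-iodo-2-methoxyphenol (COc1cc(I)ccc1O), and returns at 14.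
- Copper-catalysed O-propargylation with 8 (DBU, CuCl2 cat., MeCN) should give 4-iodo-2-methoxy-1-[(2-methylbut-3-yn-2-yl)oxy]benzene F9.
- Claisen rearrangement and cyclisation of F9 (N,N-diethylaniline, 190 °C) should give 6-iodo-8-methoxy-2,2-dimethyl-2H-chromene F10.
- Thiolate O-demethylation of F10 (NaSEt, DMF, 110 °C, dark) should give 14.

**Further compounds**

F1 | step 9 | 2-{2,2-dimethyl-8-[(triisopropylsilyl)oxy]-2H-chromen-6-yl}-4,4,5,5-tetramethyl-1,3,2-dioxaborolane | CC(C)[Si](Oc1cc(B2OC(C)(C)C(C)(C)O2)cc2c1OC(C)(C)C=C2)(C(C)C)C(C)C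
F2 | step 9 | 1-{2-hydroxy-6-methoxy-4-[(triisopropylsilyl)oxy]phenyl}ethan-1-one | COc1cc(O[Si](C(C)C)(C(C)C)C(C)C)cc(O)c1C(C)=O
F3 | step 9 | (E)-3-(dimethylamino)-1-{2-hydroxy-6-methoxy-4-[(triisopropylsilyl)oxy]phenyl}prop-2-en-1-one | COc1cc(O[Si](C(C)C)(C(C)C)C(C)C)cc(O)c1C(=O)/C=C/N(C)C
F4 | step 9 | 3-iodo-5-methoxy-7-[(triisopropylsilyl)oxy]-4H-chromen-4-one | COc1cc(O[Si](C(C)C)(C(C)C)C(C)C)cc2c1C(=O)C(I)=CO2
F5 | step 9 | 3-{2,2-dimethyl-8-[(triisopropylsilyl)oxy]-2H-chromen-6-yl}-5-methoxy-7-[(triisopropylsilyl)oxy]-4H-chromen-4-one | COc1cc(O[Si](C(C)C)(C(C)C)C(C)C)cc2c1C(=O)C(c1cc(O[Si](C(C)C)(C(C)C)C(C)C)c3c(c1)C=CC(C)(C)O3)=CO2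
F6 | step 9 | (3S,4S)-cis-3-{2,2-dimethyl-8-[(triisopropylsilyl)oxy]-2H-chromen-6-yl}-5-methoxy-7-[(triisopropylsilyl)oxy]chroman-4-ol | COc1cc(O[Si](C(C)C)(C(C)C)C(C)C)cc2c1[C@@H](O)[C@@H](c1cc(O[Si](C(C)C)(C(C)C)C(C)C)c3c(c1)C=CC(C)(C)O3)CO2
F7 | step 8 | 1-{2,6-dimethoxy-4-[(triisopropylsilyl)oxy]phenyl}ethan-1-one | COc1cc(O[Si](C(C)C)(C(C)C)C(C)C)cc(OC)c1C(C)=O
F8 | step 8 | 1-{2,6-dimethoxy-4-[(triisopropylsilyl)oxy]phenyl}-2-{2,2-dimethyl-8-[(triisopropylsilyl)oxy]-2H-chromen-6-yl}ethan-1-one | COc1cc(O[Si](C(C)C)(C(C)C)C(C)C)cc(OC)c1C(=O)Cc1cc(O[Si](C(C)C)(C(C)C)C(C)C)c2c(c1)C=CC(C)(C)O2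
F9 | step 6 | 4-iodo-2-methoxy-1-[(2-methylbut-3-yn-2-yl)oxy]benzene | COc1cc(I)ccc1OC(C)(C)C#C
F10 | step 6 | 6-iodo-8-methoxy-2,2-dimethyl-2H-chromene | COc1cc(I)cc2c1OC(C)(C)C=C2
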